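The bond that carries the strategy is O1–C2 of the 2,3-dihydrobenzofuran, formed last, after its C3 stereocentre is in place. C2 is a benzylic carbon para to the free phenol of the 4-hydroxy-3-methoxyphenyl ring (ring A), so DDQ can turn it into the exocyclic carbon of a p-quinone methide; the phenol oxygen on C7a of the brominated ring (ring B) then adds to it. One operation closes the furan ring, makes the C–O bond and sets C2 trans to C3. The precursor is an (S)-2-(5-bromo-2-hydroxy-3-methoxyphenyl)-3-(4-hydroxy-3-methoxyphenyl)propyl silyl ether from an auxiliary alkylation; the same imide also supplies the west half, joined by lactone alkylation.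

Key step: step 12

Remark on the chemistry: the magnesium-halide anti-aldol of step 16 is taken to follow the chelated-enolate sense of induction (same enolate face as the alkylation of step 8); the fallback for that step does not depend on this.

Abbreviations in names: TBS = tert-butyldimethylsilyl; ArE = (2R,3S)-2-[4-(allyloxy)-3-methoxyphenyl]-3-(TBS-oxymethyl)-7-methoxy-2,3-dihydro-1-benzofuran-5-yl; ArW = 4-(allyloxy)-3-[(1S,2S)-1-[4-(allyloxy)-3-methoxyphenyl]-1,3-bis(TBS-oxy)propan-2-yl]-5-methoxyphenyl.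

Step 1
Reactants: 1 5-bromo-2-hydroxy-3-methoxybenzaldehyde; 2 allyl bromide
Product: 3 2-(allyloxy)-5-bromo-3-methoxybenzaldehyde
Conditions: K2CO3, DMF, rt
Reagents that add atoms: none
Why: Williamson etherification of the phenoxide (SN2) masks the phenol as an ether that tolerates ylide, enolate, hydride and organolithium chemistry and is removed later by zerovalent palladium.

Step 2
Reactants: 3
Product: 4 2-(allyloxy)-5-bromo-1-methoxy-3-(2-methoxyvinyl)benzene (E/Z mixture)
Conditions: Ph3P(CH2OMe)Cl, KOt-Bu, THF, 0 °C to rt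
Reagents that add atoms: (methoxymethyl)triphenylphosphonium chloride, COC[P+](c1ccccc1)(c1ccccc1)c1ccccc1.[Cl-]
Why: Wittig reaction of the non-enolisable aryl aldehyde with the methoxymethylene ylide adds the one carbon needed for the arylacetic acid, and both alkene isomers lead to the same aldehyde.

Step 3
Reactants: 4
Product: 6 2-[2-(allyloxy)-5-bromo-3-methoxyphenyl]acetic acid, via arylacetaldehyde 5 (not isolated)
Conditions: 2 M HCl, THF, 40 °C; then NaH2PO4 buffer, t-BuOH, 2-methyl-2-butene, NaClO2, 0 °C to rt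
Reagents that add atoms: water, O; sodium chlorite, [Na+].[O-]Cl=O
Why: Acid hydrolysis of the enol ether gives the arylacetaldehyde, which is oxidised in the same vessel by the Pinnick (chlorite) oxidation, 2-methyl-2-butene scavenging hypochlorite so that the allyl ether and the electron-rich ring are spared.

Step 4
Reactants: 6; 7 (S)-4-benzyloxazolidin-2-one
Product: 9 (S)-4-benzyl-3-{2-[2-(allyloxy)-5-bromo-3-methoxyphenyl]acetyl}oxazolidin-2-one, via mixed pivalic anhydride 8 (not isolated)
Conditions: t-BuCOCl, Et3N, THF, −20 °C; then LiCl, 7, −20 °C to rt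
Reagents that add atoms: none
Why: N-acylation of the oxazolidinone through the mixed pivalic anhydride with LiCl activation needs no strong base, which avoids ketene formation from the arylacetic acid.

Step 5
Reactants: 10 vanillin (4-hydroxy-3-methoxybenzaldehyde); 2 allyl bromide
Product: 11 4-(allyloxy)-3-methoxybenzaldehyde
Conditions: K2CO3, DMF, rt
Reagents that add atoms: none
Why: Williamson etherification of the vanillin phenoxide (SN2) gives the aldehyde used both for the aldol of step 16 and for the benzylic bromide of step 7.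

Step 6
Reactants: 11
Product: 12 [4-(allyloxy)-3-methoxyphenyl]methanol
Conditions: NaBH4, MeOH, 0 °C
Reagents that add atoms: none
Why: Borohydride reduction of the aryl aldehyde to the benzylic alcohol is chemoselective in the presence of the allyl ether.

Step 7
Reactants: 12
Product: 13 1-(allyloxy)-4-(bromomethyl)-2-methoxybenzene
Conditions: PBr3, Et2O, 0 °C
Reagents that add atoms: phosphorus tribromide, BrP(Br)Br
Why: Bromination of the electron-rich benzylic alcohol with PBr3 by way of the phosphite ester gives the reactive alkylating agent, which is used without storage.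

Step 8
Reactants: 9; 13
Product: 15 (S)-4-benzyl-3-[(2S)-2-[2-(allyloxy)-5-bromo-3-methoxyphenyl]-3-[4-(allyloxy)-3-methoxyphenyl]propanoyl]oxazolidin-2-one, via sodium (Z)-enolate 14 (not isolated)
Conditions: NaN(SiMe3)2, THF, −78 °C; then 13, −78 to −40 °C
Reagents that add atoms: none
Why: Evans asymmetric alkylation, in which the chelated (Z)-enolate takes the benzylic bromide on the face away from the C4 benzyl group of the auxiliary, sets the (2S) centre that becomes C3 of the dihydrobenzofuran.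

Step 9
Reactants: 15
Product: 16 (2S)-2-[2-(allyloxy)-5-bromo-3-methoxyphenyl]-3-[4-(allyloxy)-3-methoxyphenyl]propan-1-ol
Conditions: LiBH4, MeOH (1 equiv), THF, 0 °C
Reagents that add atoms: none
Why: Reductive cleavage of the N-acyloxazolidinone with LiBH4 gives the primary alcohol under conditions too mild to epimerise the benzylic centre, and the auxiliary is recovered.

Step 10
Reactants: 16
Product: 17 tert-butyl{(2S)-2-[2-(allyloxy)-5-bromo-3-methoxyphenyl]-3-[4-(allyloxy)-3-methoxyphenyl]propoxy}dimethylsilane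
Conditions: TBSCl, imidazole, CH2Cl2, rt
Reagents that add atoms: tert-butyldimethylsilyl chloride, CC(C)(C)[Si](C)(C)Cl
Why: Imidazole-mediated silylation protects the primary alcohol through the oxidation, organolithium and enolate steps until the fluoride step at the end.

Step 11
Reactants: 17
Product: 18 4-bromo-2-[(2S)-1-(TBS-oxy)-3-(4-hydroxy-3-methoxyphenyl)propan-2-yl]-6-methoxyphenol
Conditions: Pd(PPh3)4 (5 mol%), morpholine, THF, rt
Reagents that add atoms: none
Why: Tsuji–Trost deallylation, in which zerovalent palladium ionises both aryl allyl ethers at room temperature and morpholine traps the allyl groups, frees both phenols while oxidative addition to the electron-rich aryl bromide remains far slower.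

Step 12
Reactants: 18
Product: 20 4-[(2R,3S)-5-bromo-3-(TBS-oxymethyl)-7-methoxy-2,3-dihydro-1-benzofuran-2-yl]-2-methoxyphenol (2,3-trans), via p-quinone methide 19 (not isolated)
Conditions: DDQ (1.05 equiv), 4 Å molecular sieves, CH2Cl2, 0 °C
Reagents that add atoms: none
Why: DDQ removes hydride from the propyl C3 methylene of 18 (the future C2), the only benzylic position para to a free phenol, to give p-quinone methide 19, and the ring B phenol oxygen then adds to the exocyclic methide carbon while ring A regains aromaticity. The closest known reaction type is the DDQ cyclisation of 2'-hydroxyisoflavans to pterocarpans, together with the phenol capture of quinone methides that forms 8–5' neolignans. The dihydrofuran ring closes in a 5-exo-trig mode. The new C2 centre is controlled by the existing C3 centre: the aryl group settles trans to the silyloxymethyl group, which is the less hindered approach and, because the addition can reverse through the quinone methide, also the thermodynamic outcome. The step needs oxidation of ring A only and retention of the C3 configuration; ring B carries bromine para to its phenol so it cannot form a second p-quinone methide, and fast intramolecular capture at 0 °C with only a slight excess of DDQ should outrun tautomerisation to the stilbene and further dehydrogenation to the benzofuran.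

Step 13
Reactants: 20; 2 allyl bromide
Product: 21 tert-butyl{[(2R,3S)-2-[4-(allyloxy)-3-methoxyphenyl]-5-bromo-7-methoxy-2,3-dihydro-1-benzofuran-3-yl]methoxy}dimethylsilane (ArE–Br)
Conditions: K2CO3, acetone, rt
Reagents that add atoms: none
Why: Williamson etherification of the ring A phenol (SN2) masks it before the organolithium and enolate steps, and carbonate at room temperature is too mild to reopen the benzylic aryl ether through the quinone methide.

Step 14
Reactants: 21
Product: 24 ArE–CH2OH, via aryllithium 22 (not isolated), via aldehyde 23 (not isolated)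
Conditions: n-BuLi, THF, −78 °C; DMF, −78 to 0 °C; then MeOH, NaBH4, 0 °C
Reagents that add atoms: N,N-dimethylformamide, CN(C)C=O
Why: Bromine–lithium exchange is faster than any deprotonation at −78 °C, the aryllithium is formylated by DMF, and the aldehyde released on adding methanol is reduced in the same vessel by borohydride (one-pot formylation and reduction).

Step 15
Reactants: 24
Product: 25 ArE–CH2Br
Conditions: CBr4, PPh3, CH2Cl2, 0 °C
Reagents that add atoms: tetrabromomethane, BrC(Br)(Br)Br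
Why: The Appel reaction turns the benzylic alcohol into the bromide under neutral conditions that leave the silyl ether, the allyl ether and the benzylic C2–O bond intact.

Step 16
Reactants: 9; 11
Product: 26 (S)-4-benzyl-3-[(2R,3S)-2-[2-(allyloxy)-5-bromo-3-methoxyphenyl]-3-[4-(allyloxy)-3-methoxyphenyl]-3-(trimethylsilyloxy)propanoyl]oxazolidin-2-one
Conditions: MgCl2 (20 mol%), Et3N, Me3SiCl, EtOAc, rt
Reagents that add atoms: chlorotrimethylsilane, C[Si](C)(C)Cl
Why: Magnesium-halide-catalysed direct anti-aldol of an N-acyloxazolidinone (Evans type), in which soft enolisation gives the chelated (Z)-magnesium enolate and the non-enolisable aryl aldehyde adds through a boat transition state to the face away from the auxiliary benzyl group, should set C2 in the same sense as step 8 and C3 anti to it, while silylation of the aldolate turns the catalyst over and blocks retro-aldol.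

Step 17
Reactants: 26
Product: 28 (1S,2S)-2-[2-(allyloxy)-5-bromo-3-methoxyphenyl]-1-[4-(allyloxy)-3-methoxyphenyl]propane-1,3-diol, via silyl ether alcohol 27 (not isolated)
Conditions: LiBH4, MeOH (1 equiv), THF, 0 °C; then K2CO3, MeOH, rt
Reagents that add atoms: none
Why: LiBH4 reductively cleaves the imide while the trimethylsilyl ether still blocks retro-aldol, and carbonate-catalysed methanolysis then frees the secondary hydroxyl without exposing the benzylic carbinol to acid.

Step 18
Reactants: 28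
Product: 29 (1S,2S)-2-[2-(allyloxy)-5-bromo-3-methoxyphenyl]-1-[4-(allyloxy)-3-methoxyphenyl]-1,3-bis(TBS-oxy)propane (ArW–Br)
Conditions: TBSOTf, 2,6-lutidine, CH2Cl2, −20 to 0 °C
Reagents that add atoms: tert-butyldimethylsilyl trifluoromethanesulfonate, CC(C)(C)[Si](C)(C)OS(=O)(=O)C(F)(F)F
Why: Silylation of both hydroxyls with the silyl triflate and a hindered pyridine base protects the diol, the triflate being needed for the crowded benzylic secondary hydroxyl.

Step 19
Reactants: 29
Product: 32 ArW–CH2OH, via aryllithium 30 (not isolated), via aldehyde 31 (not isolated)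
Conditions: n-BuLi, THF, −78 °C; DMF, −78 to 0 °C; then MeOH, NaBH4, 0 °C
Reagents that add atoms: N,N-dimethylformamide, CN(C)C=O
Why: The same one-pot bromine–lithium exchange, formylation and borohydride reduction as in step 14 converts the aryl bromide into the benzylic alcohol without touching the silyl or allyl ethers.

Step 20
Reactants: 32
Product: 33 ArW–CH2Br
Conditions: CBr4, PPh3, CH2Cl2, 0 °C
Reagents that add atoms: tetrabromomethane, BrC(Br)(Br)Br
Why: The Appel reaction gives the benzylic bromide under neutral conditions that spare the acid-sensitive benzylic silyl ether.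

Step 21
Reactants: 7 (S)-4-benzyloxazolidin-2-one; 34 methyl 4-chloro-4-oxobutanoate
Product: 35 methyl 4-[(4S)-4-benzyl-2-oxooxazolidin-3-yl]-4-oxobutanoate
Conditions: Et3N, DMAP (cat.), CH2Cl2, 0 °C to rt
Reagents that add atoms: none
Why: DMAP-catalysed N-acylation of the oxazolidinone by the acid chloride gives the succinate imide, whose imide α-methylene is far more acidic than the ester α-methylene.

Step 22
Reactants: 35; 33
Product: 37 methyl (3S)-3-(ArW-methyl)-4-[(4S)-4-benzyl-2-oxooxazolidin-3-yl]-4-oxobutanoate, via sodium (Z)-enolate 36 (not isolated)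
Conditions: NaN(SiMe3)2, THF, −78 °C; then 33, −78 to −40 °C
Reagents that add atoms: none
Why: Evans asymmetric alkylation, in which the base removes the imide α-proton selectively and the chelated (Z)-enolate takes the benzylic bromide on the face away from the auxiliary benzyl group, sets the (3S) centre that becomes C4 of the lactone.

Step 23
Reactants: 37
Product: 39 (4S)-4-(ArW-methyl)dihydrofuran-2(3H)-one, via hydroxy ester 38 (not isolated)
Conditions: NaBH4, THF/H2O, 0 °C to rt; then DBU (cat.), CH2Cl2, rt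
Reagents that add atoms: none
Why: Borohydride in aqueous THF reductively cleaves the N-acyloxazolidinone without reducing the methyl ester, and the γ-hydroxy ester then lactonises (5-exo-trig transesterification), so the centre set in step 22 is carried over unchanged.

Step 24
Reactants: 39; 25
Product: 41 (3S,4S)-3-(ArE-methyl)-4-(ArW-methyl)dihydrofuran-2(3H)-one, via lithium enolate 40 (not isolated)
Conditions: LiN(SiMe3)2, THF, −78 °C; then 25, DMPU, −78 to −30 °C
Reagents that add atoms: none
Why: Alkylation of the lithium enolate of a 4-substituted butyrolactone, in which the benzylic bromide approaches the enolate face opposite the C4 substituent, sets C3 trans to C4 as in the standard construction of dibenzylbutyrolactone lignans.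

Step 25
Reactants: 41
Product: 42 (3S,4S)-3-{[(2R,3S)-2-[4-(allyloxy)-3-methoxyphenyl]-3-(hydroxymethyl)-7-methoxy-2,3-dihydro-1-benzofuran-5-yl]methyl}-4-{4-(allyloxy)-3-[(1S,2S)-1-[4-(allyloxy)-3-methoxyphenyl]-1,3-dihydroxypropan-2-yl]-5-methoxybenzyl}dihydrofuran-2(3H)-one
Conditions: Bu4NF, AcOH, THF, rt
Reagents that add atoms: none
Why: Fluoride-mediated cleavage of the three silyl ethers, buffered with acetic acid to protect the lactone and its C3 centre, is carried out while all four phenols are still allylated so that no quinone methide can form at the benzylic carbinol.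

Step 26
Reactants: 42
Product: 43 (3S,4S)-3-{[(2R,3S)-2-(4-hydroxy-3-methoxyphenyl)-3-(hydroxymethyl)-7-methoxy-2,3-dihydro-1-benzofuran-5-yl]methyl}-4-{4-hydroxy-3-[(1S,2S)-1,3-dihydroxy-1-(4-hydroxy-3-methoxyphenyl)propan-2-yl]-5-methoxybenzyl}dihydrofuran-2(3H)-one
Conditions: Pd(PPh3)4 (10 mol%), N-methylaniline, THF, rt
Reagents that add atoms: none
Why: Tsuji–Trost deallylation under near-neutral conditions, in which zerovalent palladium ionises the four aryl allyl ethers and the weakly basic aniline traps the allyl groups, should leave the benzylic alcohol, the benzylic ether of the dihydrobenzofuran and the lactone untouched.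

Compound list
1 | 5-bromo-2-hydroxy-3-methoxybenzaldehyde | COc1cc(Br)cc(C=O)c1O | starting material
2 | allyl bromide | C=CCBr | starting material
3 | 2-(allyloxy)-5-bromo-3-methoxybenzaldehyde | COc1cc(Br)cc(C=O)c1OCC=C | intermediate
4 | 2-(allyloxy)-5-bromo-1-methoxy-3-(2-methoxyvinyl)benzene (E/Z mixture) | COC=Cc1cc(Br)cc(OC)c1OCC=C | intermediate
5 | 2-[2-(allyloxy)-5-bromo-3-methoxyphenyl]acetaldehyde | O=CCc1cc(Br)cc(OC)c1OCC=C | intermediate
6 | 2-[2-(allyloxy)-5-bromo-3-methoxyphenyl]acetic acid | OC(=O)Cc1cc(Br)cc(OC)c1OCC=C | intermediate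
7 | (S)-4-benzyloxazolidin-2-one | O=C1N[C@@H](Cc2ccccc2)CO1 | starting material
8 | 2-[2-(allyloxy)-5-bromo-3-methoxyphenyl]acetic pivalic anhydride | CC(C)(C)C(=O)OC(=O)Cc1cc(Br)cc(OC)c1OCC=C | intermediate
9 | (S)-4-benzyl-3-{2-[2-(allyloxy)-5-bromo-3-methoxyphenyl]acetyl}oxazolidin-2-one | O=C(Cc1cc(Br)cc(OC)c1OCC=C)N1[C@@H](Cc2ccccc2)COC1=O | intermediate
10 | vanillin | COc1cc(C=O)ccc1O | starting material
11 | 4-(allyloxy)-3-methoxybenzaldehyde | COc1cc(C=O)ccc1OCC=C | intermediate
12 | [4-(allyloxy)-3-methoxyphenyl]methanol | COc1cc(CO)ccc1OCC=C | intermediate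
13 | 1-(allyloxy)-4-(bromomethyl)-2-methoxybenzene | COc1cc(CBr)ccc1OCC=C | intermediate
14 | sodium (Z)-enolate of 9 | [Na+].[O-]/C(=C\c1cc(Br)cc(OC)c1OCC=C)N1[C@@H](Cc2ccccc2)COC1=O | intermediate
15 | (S)-4-benzyl-3-[(2S)-2-[2-(allyloxy)-5-bromo-3-methoxyphenyl]-3-[4-(allyloxy)-3-methoxyphenyl]propanoyl]oxazolidin-2-one | Brc1cc(OC)c(OCC=C)c(c1)[C@@H](C(=O)N1[C@@H](Cc2ccccc2)COC1=O)Cc1ccc(OCC=C)c(OC)c1 | intermediate
16 | (2S)-2-[2-(allyloxy)-5-bromo-3-methoxyphenyl]-3-[4-(allyloxy)-3-methoxyphenyl]propan-1-ol | Brc1cc(OC)c(OCC=C)c(c1)[C@@H](CO)Cc1ccc(OCC=C)c(OC)c1 | intermediate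
17 | TBS ether of 16 | Brc1cc(OC)c(OCC=C)c(c1)[C@@H](CO[Si](C)(C)C(C)(C)C)Cc1ccc(OCC=C)c(OC)c1 | intermediate
18 | 4-bromo-2-[(2S)-1-(TBS-oxy)-3-(4-hydroxy-3-methoxyphenyl)propan-2-yl]-6-methoxyphenol | Brc1cc(OC)c(O)c(c1)[C@@H](CO[Si](C)(C)C(C)(C)C)Cc1ccc(O)c(OC)c1 | intermediate
19 | 4-[(2S)-2-(5-bromo-2-hydroxy-3-methoxyphenyl)-3-(TBS-oxy)propylidene]-2-methoxycyclohexa-2,5-dien-1-one | Brc1cc(OC)c(O)c(c1)[C@@H](CO[Si](C)(C)C(C)(C)C)C=C1C=CC(=O)C(OC)=C1 | intermediate
20 | 4-[(2R,3S)-5-bromo-3-(TBS-oxymethyl)-7-methoxy-2,3-dihydro-1-benzofuran-2-yl]-2-methoxyphenol | Brc1cc(OC)c2c(c1)[C@@H](CO[Si](C)(C)C(C)(C)C)[C@H](c1ccc(O)c(OC)c1)O2 | intermediate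
21 | ArE–Br | Brc1cc(OC)c2c(c1)[C@@H](CO[Si](C)(C)C(C)(C)C)[C@H](c1ccc(OCC=C)c(OC)c1)O2 | intermediate
22 | ArE–Li | [Li]c1cc(OC)c2c(c1)[C@@H](CO[Si](C)(C)C(C)(C)C)[C@H](c1ccc(OCC=C)c(OC)c1)O2 | intermediate
23 | ArE–CHO | O=Cc1cc(OC)c2c(c1)[C@@H](CO[Si](C)(C)C(C)(C)C)[C@H](c1ccc(OCC=C)c(OC)c1)O2 | intermediate
24 | ArE–CH2OH | OCc1cc(OC)c2c(c1)[C@@H](CO[Si](C)(C)C(C)(C)C)[C@H](c1ccc(OCC=C)c(OC)c1)O2 | intermediate
25 | ArE–CH2Br | BrCc1cc(OC)c2c(c1)[C@@H](CO[Si](C)(C)C(C)(C)C)[C@H](c1ccc(OCC=C)c(OC)c1)O2 | intermediate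
26 | (S)-4-benzyl-3-[(2R,3S)-2-[2-(allyloxy)-5-bromo-3-methoxyphenyl]-3-[4-(allyloxy)-3-methoxyphenyl]-3-(trimethylsilyloxy)propanoyl]oxazolidin-2-one | COc1cc([C@@H](O[Si](C)(C)C)[C@H](C(=O)N2[C@@H](Cc3ccccc3)COC2=O)c2cc(Br)cc(OC)c2OCC=C)ccc1OCC=C | intermediate
27 | (2S,3S)-2-[2-(allyloxy)-5-bromo-3-methoxyphenyl]-3-[4-(allyloxy)-3-methoxyphenyl]-3-(trimethylsilyloxy)propan-1-ol | COc1cc([C@@H](O[Si](C)(C)C)[C@H](CO)c2cc(Br)cc(OC)c2OCC=C)ccc1OCC=C | intermediate
28 | (1S,2S)-2-[2-(allyloxy)-5-bromo-3-methoxyphenyl]-1-[4-(allyloxy)-3-methoxyphenyl]propane-1,3-diol | COc1cc([C@@H](O)[C@H](CO)c2cc(Br)cc(OC)c2OCC=C)ccc1OCC=C | intermediate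
29 | ArW–Br | COc1cc([C@@H](O[Si](C)(C)C(C)(C)C)[C@H](CO[Si](C)(C)C(C)(C)C)c2cc(Br)cc(OC)c2OCC=C)ccc1OCC=C | intermediate
30 | ArW–Li | COc1cc([C@@H](O[Si](C)(C)C(C)(C)C)[C@H](CO[Si](C)(C)C(C)(C)C)c2cc([Li])cc(OC)c2OCC=C)ccc1OCC=C | intermediate
31 | ArW–CHO | COc1cc([C@@H](O[Si](C)(C)C(C)(C)C)[C@H](CO[Si](C)(C)C(C)(C)C)c2cc(C=O)cc(OC)c2OCC=C)ccc1OCC=C | intermediate
32 | ArW–CH2OH | COc1cc([C@@H](O[Si](C)(C)C(C)(C)C)[C@H](CO[Si](C)(C)C(C)(C)C)c2cc(CO)cc(OC)c2OCC=C)ccc1OCC=C | intermediate
33 | ArW–CH2Br | COc1cc([C@@H](O[Si](C)(C)C(C)(C)C)[C@H](CO[Si](C)(C)C(C)(C)C)c2cc(CBr)cc(OC)c2OCC=C)ccc1OCC=C | intermediate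
34 | methyl 4-chloro-4-oxobutanoate | COC(=O)CCC(Cl)=O | starting material
35 | methyl 4-[(4S)-4-benzyl-2-oxooxazolidin-3-yl]-4-oxobutanoate | COC(=O)CCC(=O)N1[C@@H](Cc2ccccc2)COC1=O | intermediate
36 | sodium (Z)-enolate of 35 | [Na+].[O-]/C(=C\CC(=O)OC)N1[C@@H](Cc2ccccc2)COC1=O | intermediate
37 | methyl (3S)-3-(ArW-methyl)-4-[(4S)-4-benzyl-2-oxooxazolidin-3-yl]-4-oxobutanoate | COc1cc([C@@H](O[Si](C)(C)C(C)(C)C)[C@H](CO[Si](C)(C)C(C)(C)C)c2cc(C[C@@H](CC(=O)OC)C(=O)N3[C@@H](Cc4ccccc4)COC3=O)cc(OC)c2OCC=C)ccc1OCC=C | intermediate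
38 | methyl (3S)-4-ArW-3-(hydroxymethyl)butanoate | COc1cc([C@@H](O[Si](C)(C)C(C)(C)C)[C@H](CO[Si](C)(C)C(C)(C)C)c2cc(C[C@@H](CC(=O)OC)CO)cc(OC)c2OCC=C)ccc1OCC=C | intermediate
39 | (4S)-4-(ArW-methyl)dihydrofuran-2(3H)-one | COc1cc([C@@H](O[Si](C)(C)C(C)(C)C)[C@H](CO[Si](C)(C)C(C)(C)C)c2cc(C[C@@H]3COC(=O)C3)cc(OC)c2OCC=C)ccc1OCC=C | intermediate
40 | lithium enolate of 39 | [Li+].COc1cc([C@@H](O[Si](C)(C)C(C)(C)C)[C@H](CO[Si](C)(C)C(C)(C)C)c2cc(C[C@@H]3COC([O-])=C3)cc(OC)c2OCC=C)ccc1OCC=C | intermediate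
41 | (3S,4S)-3-(ArE-methyl)-4-(ArW-methyl)dihydrofuran-2(3H)-one | COc1cc([C@@H](O[Si](C)(C)C(C)(C)C)[C@H](CO[Si](C)(C)C(C)(C)C)c2cc(C[C@@H]3COC(=O)[C@H]3Cc3cc(OC)c4c(c3)[C@@H](CO[Si](C)(C)C(C)(C)C)[C@H](c3ccc(OCC=C)c(OC)c3)O4)cc(OC)c2OCC=C)ccc1OCC=C | intermediate
42 | tetra-O-allyl ether of the target (all four phenols allylated, all alcohols free) | COc1cc([C@@H](O)[C@H](CO)c2cc(C[C@@H]3COC(=O)[C@H]3Cc3cc(OC)c4c(c3)[C@@H](CO)[C@H](c3ccc(OCC=C)c(OC)c3)O4)cc(OC)c2OCC=C)ccc1OCC=C | intermediate
43 | (3S,4S)-3-{[(2R,3S)-2-(4-hydroxy-3-methoxyphenyl)-3-(hydroxymethyl)-7-methoxy-2,3-dihydro-1-benzofuran-5-yl]methyl}-4-{4-hydroxy-3-[(1S,2S)-1,3-dihydroxy-1-(4-hydroxy-3-methoxyphenyl)propan-2-yl]-5-methoxybenzyl}dihydrofuran-2(3H)-one | COc1cc([C@@H](O)[C@H](CO)c2cc(C[C@@H]3COC(=O)[C@H]3Cc3cc(OC)c4c(c3)[C@@H](CO)[C@H](c3ccc(O)c(OC)c3)O4)cc(OC)c2O)ccc1O | target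

Total step count: 26
Longest linear sequence: 15 steps (1, 2, 3, 4, 8, 9, 10, 11, 12, 13, 14, 15, 24, 25, 26)

Steps most likely to fail

Step 12. What may go wrong: tautomerisation of the quinone methide to the stilbene with loss of the C3 configuration, competing hydride loss from the ring B benzylic C–H, or further dehydrogenation of the product to the benzofuran. The fallback replaces C–H oxidation by an ionic ring closure at a carbinol; it sets out from diol 28 and comes back to the route at 20. Selective silylation of the primary hydroxyl of 28 (TBSCl, imidazole, CH2Cl2, 0 °C) should give mono-TBS diol F1. Removal of both allyl groups as in step 11 should give bisphenol carbinol F2. Mitsunobu cyclodehydration (PPh3, DIAD, THF, 0 °C) should then let the ring B phenol displace the activated benzylic hydroxyl with inversion, which from the (1S) carbinol gives the 2,3-trans compound 20. Any leak through the quinone methide would end at the same trans isomer.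

Step 16. What may go wrong: poor anti selectivity or attack on the other enolate face, or retro-aldol of the crowded aryl/aryl adduct before it is silylated. The fallback uses a boron syn-aldol followed by inversion of the carbinol; it sets out from acid 6 and comes back at 29.
- Acylation of (R)-4-benzyloxazolidin-2-one with 6 under the conditions of step 4 should give ent-auxiliary imide F3.
- The Evans boron aldol (Bu2BOTf, i-Pr2NEt, CH2Cl2, −78 °C, then 11) should give syn-aldol adduct F4, with C2 in the required sense and C3 epimeric.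
- LiBH4 reduction should give syn-diol F5, and selective silylation of the primary hydroxyl (TBSCl, imidazole) should give mono-TBS syn-diol F6.
- Mitsunobu inversion (4-nitrobenzoic acid, PPh3, DIAD, THF) should give 4-nitrobenzoate F7, and methanolysis (K2CO3, MeOH) should give mono-TBS diol F1, the compound of the first fallback.
- Silylation of the secondary hydroxyl (TBSOTf, 2,6-lutidine) should give 29.

Step 24. What may go wrong: sluggish alkylation of the bulky enolate by the bulky bromide, double alkylation, or erosion of the trans selectivity. The fallback replaces the SN2 alkylation by aldol condensation and conjugate reduction; it sets out from lactone 39 and aldehyde 23 (isolated by leaving out the borohydride stage of step 14) and comes back at 41. Aldol addition of the lithium enolate of 39 (LiN(SiMe3)2, THF, −78 °C) to 23 should give aldol adduct F8 as a mixture at the two new centres. Mesylation and elimination (MsCl, Et3N, then DBU) should give arylidene lactone F9. Conjugate reduction with LiBH(s-Bu)3 (THF, −78 °C), followed by equilibration with DBU, should give the thermodynamically favoured trans lactone 41.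

Further compounds
F1 | step 12 | (1S,2S)-2-[2-(allyloxy)-5-bromo-3-methoxyphenyl]-1-[4-(allyloxy)-3-methoxyphenyl]-3-(TBS-oxy)propan-1-ol | COc1cc([C@@H](O)[C@H](CO[Si](C)(C)C(C)(C)C)c2cc(Br)cc(OC)c2OCC=C)ccc1OCC=C
F2 | step 12 | 4-bromo-2-[(1S,2S)-3-(TBS-oxy)-1-hydroxy-1-(4-hydroxy-3-methoxyphenyl)propan-2-yl]-6-methoxyphenol | COc1cc([C@@H](O)[C@H](CO[Si](C)(C)C(C)(C)C)c2cc(Br)cc(OC)c2O)ccc1O
F3 | step 16 | (R)-4-benzyl-3-{2-[2-(allyloxy)-5-bromo-3-methoxyphenyl]acetyl}oxazolidin-2-one | O=C(Cc1cc(Br)cc(OC)c1OCC=C)N1[C@H](Cc2ccccc2)COC1=O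
F4 | step 16 | (R)-4-benzyl-3-[(2R,3R)-2-[2-(allyloxy)-5-bromo-3-methoxyphenyl]-3-[4-(allyloxy)-3-methoxyphenyl]-3-hydroxypropanoyl]oxazolidin-2-one | COc1cc([C@H](O)[C@H](C(=O)N2[C@H](Cc3ccccc3)COC2=O)c2cc(Br)cc(OC)c2OCC=C)ccc1OCC=C
F5 | step 16 | (1R,2S)-2-[2-(allyloxy)-5-bromo-3-methoxyphenyl]-1-[4-(allyloxy)-3-methoxyphenyl]propane-1,3-diol | COc1cc([C@H](O)[C@H](CO)c2cc(Br)cc(OC)c2OCC=C)ccc1OCC=C
F6 | step 16 | (1R,2S)-2-[2-(allyloxy)-5-bromo-3-methoxyphenyl]-1-[4-(allyloxy)-3-methoxyphenyl]-3-(TBS-oxy)propan-1-ol | COc1cc([C@H](O)[C@H](CO[Si](C)(C)C(C)(C)C)c2cc(Br)cc(OC)c2OCC=C)ccc1OCC=C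
F7 | step 16 | (1S,2S)-2-[2-(allyloxy)-5-bromo-3-methoxyphenyl]-1-[4-(allyloxy)-3-methoxyphenyl]-3-(TBS-oxy)propyl 4-nitrobenzoate | COc1cc([C@@H](OC(=O)c2ccc(cc2)[N+]([O-])=O)[C@H](CO[Si](C)(C)C(C)(C)C)c2cc(Br)cc(OC)c2OCC=C)ccc1OCC=C
F8 | step 24 | (4S)-3-[ArE(hydroxy)methyl]-4-(ArW-methyl)dihydrofuran-2(3H)-one (mixture at C3 and the carbinol carbon) | COc1cc([C@@H](O[Si](C)(C)C(C)(C)C)[C@H](CO[Si](C)(C)C(C)(C)C)c2cc(C[C@@H]3COC(=O)C3C(O)c3cc(OC)c4c(c3)[C@@H](CO[Si](C)(C)C(C)(C)C)[C@H](c3ccc(OCC=C)c(OC)c3)O4)cc(OC)c2OCC=C)ccc1OCC=C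
F9 | step 24 | (4S,E)-3-(ArE-methylidene)-4-(ArW-methyl)dihydrofuran-2(3H)-one | COc1cc([C@@H](O[Si](C)(C)C(C)(C)C)[C@H](CO[Si](C)(C)C(C)(C)C)c2cc(C[C@@H]3COC(=O)/C3=C/c3cc(OC)c4c(c3)[C@@H](CO[Si](C)(C)C(C)(C)C)[C@H](c3ccc(OCC=C)c(OC)c3)O4)cc(OC)c2OCC=C)ccc1OCC=C
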